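**Retrosynthetic overview**
1. The target is (2S,4S,6S), with aryl and side chain cis-diequatorial and the 4-OH axial. It comes from the fully protected oxane by desilylation and hydrogenolysis of four O-benzyl groups.
2. The C2–H bond comes from axial Et3SiH reduction of a 2-aryl oxocarbenium ion. That ion comes from a lactol, made by joining an aryllithium to a 4-silyloxy δ-lactone (C2–aryl bond).
3. The δ-lactone comes from a syn-(3S,5S)-3,5-dihydroxyheptanoate. The diol comes from ketoreductase reduction of a (5S)-5-hydroxy-3-oxoheptanoate, itself the Claisen extension of an (S)-β-hydroxy ester.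
4. The (S)-β-hydroxy ester comes from Ru–(S)-BINAP hydrogenation of a β-keto ester built from acetoacetate dianion and 3,4-bis(benzyloxy)benzyl chloride. The aryl bromide comes from Dakin oxidation and benzylation of 5-bromo-o-vanillin.
5. Ring order: both arenes are bought. The only ring made is the oxane, closed first as the δ-lactone and carried through the lactol into the tetrahydropyran.

Assumption: the (3S)-selective ketoreductase for compound 10 is picked from a commercial KRED screening panel, and 1, 4, 8 and 15 are catalogue chemicals.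

**Step 1**
Reactants: 1 3,4-bis(benzyloxy)benzaldehyde
Product: 2 [3,4-bis(benzyloxy)phenyl]methanol
Conditions: NaBH4, THF/MeOH, 0 °C → rt
Reagents that add atoms: none
Why: Borohydride reduction of an aromatic aldehyde is clean, the benzyl ethers are inert, and no stereocentre is formed.

**Step 2**
Reactants: 2 [3,4-bis(benzyloxy)phenyl]methanol
Product: 3 1,2-bis(benzyloxy)-4-(chloromethyl)benzene
Conditions: SOCl2 (1.2 equiv), cat. DMF, CH2Cl2, 0 °C → rt
Reagents that add atoms: thionyl chloride, O=S(Cl)Cl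
Why: Deoxychlorination of an electron-rich benzylic alcohol is fast and gives a crystalline chloride that stores better than the bromide.

**Step 3**
Reactants: 3 1,2-bis(benzyloxy)-4-(chloromethyl)benzene; 4 ethyl acetoacetate
Product: 6 ethyl 5-[3,4-bis(benzyloxy)phenyl]-3-oxopentanoate, via acetoacetate dianion 5 (not isolated)
Conditions: 4 (1.2 equiv), NaH, THF, 0 °C; n-BuLi, 0 °C; then 3, 0 °C → rt; 1 M HCl quench
Reagents that add atoms: none
Why: In the Huckin–Weiler dianion alkylation the more nucleophilic terminal carbon of 5 displaces the benzylic chloride (SN2), so only the γ-alkylated β-keto ester forms.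

**Step 4**
Reactants: 6 ethyl 5-[3,4-bis(benzyloxy)phenyl]-3-oxopentanoate
Product: 7 ethyl (3S)-5-[3,4-bis(benzyloxy)phenyl]-3-hydroxypentanoate
Conditions: RuCl2[(S)-BINAP] (0.2 mol %), H2 (50 bar), EtOH/CH2Cl2, 50 °C
Reagents that add atoms: none
Why: In the Noyori asymmetric hydrogenation the β-keto ester chelates Ru and the (S)-BINAP quadrants expose one ketone face only, which sets the first stereocentre as (3S) (future ring C6, typically ≥97 % ee) and leaves the aryl benzyl ethers untouched.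

**Step 5**
Reactants: 7 ethyl (3S)-5-[3,4-bis(benzyloxy)phenyl]-3-hydroxypentanoate; 8 tert-butyl acetate
Product: 10 tert-butyl (5S)-7-[3,4-bis(benzyloxy)phenyl]-5-hydroxy-3-oxoheptanoate, via lithium enolate 9 (not isolated)
Conditions: 8 (4 equiv), LDA (commercial solution, 4 equiv), THF, −78 °C; then 7, −78 → −20 °C; AcOH quench
Reagents that add atoms: none
Why: In this crossed Claisen condensation the non-self-condensing enolate 9 acylates at the ethyl ester, excess enolate absorbs the OH and the acidic product protons, and the carbinol centre is not involved.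

**Step 6**
Reactants: 10 tert-butyl (5S)-7-[3,4-bis(benzyloxy)phenyl]-5-hydroxy-3-oxoheptanoate
Product: 11 tert-butyl (3S,5S)-7-[3,4-bis(benzyloxy)phenyl]-3,5-dihydroxyheptanoate
Conditions: ketoreductase (KRED; NADPH-dependent carbonyl reductase, oxidoreductase class EC 1.1.1), NADP+ (cat.), i-PrOH/0.1 M K-phosphate buffer pH 7.0 (3:7), 5 % DMSO, MgSO4 (1 mM), 30 °C
Reagents that add atoms: none
Why: In this ketoreductase-catalysed asymmetric ketone reduction (the enzyme-class transformation used for statin side-chain diols) the chiral pocket delivers the NADPH hydride to the Re face of C3 regardless of the C5 carbinol, which sets (3S) and hence the syn-(3S,5S)-diol while isopropanol recycles the cofactor.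

**Step 7**
Reactants: 11 tert-butyl (3S,5S)-7-[3,4-bis(benzyloxy)phenyl]-3,5-dihydroxyheptanoate
Product: 13 (4S,6S)-6-{2-[3,4-bis(benzyloxy)phenyl]ethyl}-4-hydroxyoxan-2-one, via dihydroxy acid 12 (not isolated)
Conditions: NaOH (1.5 equiv), THF/MeOH/H2O, 40 °C; 1 M HCl to pH 3, 0 °C; then toluene, reflux (Dean–Stark)
Reagents that add atoms: none
Why: Saponification followed by thermal δ-lactonisation breaks only acyl C–O bonds, so both carbinol centres are retained, and the syn-diol gives the trans-4-hydroxy-6-alkyl lactone without generating a tert-butyl cation near the electron-rich arene.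

**Step 8**
Reactants: 13 (4S,6S)-6-{2-[3,4-bis(benzyloxy)phenyl]ethyl}-4-hydroxyoxan-2-one
Product: 14 (4S,6S)-6-{2-[3,4-bis(benzyloxy)phenyl]ethyl}-4-[(tert-butyldimethylsilyl)oxy]oxan-2-one
Conditions: TBSCl (1.5 equiv), imidazole (3 equiv), DMF, rt
Reagents that add atoms: tert-butyldimethylsilyl chloride, CC(C)(C)[Si](C)(C)Cl
Why: Corey silylation under weakly basic conditions protects the β-hydroxyl without β-elimination of the lactone.

**Step 9**
Reactants: 15 5-bromo-2-hydroxy-3-methoxybenzaldehyde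
Product: 17 5-bromo-3-methoxybenzene-1,2-diol, via aryl formate 16 (not isolated)
Conditions: 30 % H2O2 (1.2 equiv), 1 M NaOH (1.1 equiv), H2O/THF, 0 °C → rt, N2; then 1 M HCl
Reagents that add atoms: hydrogen peroxide, OO
Why: In the Dakin oxidation the ortho-hydroxy aldehyde undergoes aryl migration to formate 16, which hydrolyses in situ to the catechol with bromine para to the central oxygen.

**Step 10**
Reactants: 17 5-bromo-3-methoxybenzene-1,2-diol
Product: 18 1,2-bis(benzyloxy)-5-bromo-3-methoxybenzene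
Conditions: BnBr (2.4 equiv), K2CO3 (3 equiv), DMF, 60 °C, N2
Reagents that add atoms: benzyl bromide, BrCc1ccccc1
Why: Williamson ether synthesis on both phenoxides gives a base-stable and organolithium-stable protected aryl bromide.

**Step 11**
Reactants: 18 1,2-bis(benzyloxy)-5-bromo-3-methoxybenzene; 14 (4S,6S)-6-{2-[3,4-bis(benzyloxy)phenyl]ethyl}-4-[(tert-butyldimethylsilyl)oxy]oxan-2-one
Product: 20 (4S,6S)-2-[3,4-bis(benzyloxy)-5-methoxyphenyl]-6-{2-[3,4-bis(benzyloxy)phenyl]ethyl}-4-[(tert-butyldimethylsilyl)oxy]oxan-2-ol (anomer mixture in equilibrium with its open δ-hydroxy ketone form), via aryllithium 19 (not isolated)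
Conditions: 18 (1.3 equiv), n-BuLi (1.25 equiv), THF, −78 °C, 30 min; then 14, −78 °C, 1 h; AcOH/THF quench at −78 °C; crude product used directly
Reagents that add atoms: none
Why: Bromine–lithium exchange and then 1,2-addition to the lactone carbonyl at −78 °C, as in 2-deoxy C-aryl glycoside synthesis, outrun enolisation, and the tetrahedral alkoxide resists a second addition until the cold quench.

**Step 12**
Reactants: 20 (4S,6S)-2-[3,4-bis(benzyloxy)-5-methoxyphenyl]-6-{2-[3,4-bis(benzyloxy)phenyl]ethyl}-4-[(tert-butyldimethylsilyl)oxy]oxan-2-ol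
Product: 22 tert-butyl({(2S,4S,6S)-2-[3,4-bis(benzyloxy)-5-methoxyphenyl]-6-{2-[3,4-bis(benzyloxy)phenyl]ethyl}oxan-4-yl}oxy)dimethylsilane, via oxocarbenium ion 21 (not isolated)
Conditions: Et3SiH (5 equiv), BF3·OEt2 (2 equiv), CH2Cl2, −78 → −40 °C; sat. NaHCO3
Reagents that add atoms: none
Why: In this Kishi-type ionic reduction of a hemiketal, the half-chair of aryl-stabilised 21 holds the C6 chain pseudo-equatorial and the C4 silyloxy group pseudo-axial, and the silane attacks axially, so the new C2–H is axial and the aryl equatorial, which is (2S) and 2,6-cis.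

**Step 13**
Reactants: 22 tert-butyl({(2S,4S,6S)-2-[3,4-bis(benzyloxy)-5-methoxyphenyl]-6-{2-[3,4-bis(benzyloxy)phenyl]ethyl}oxan-4-yl}oxy)dimethylsilane
Product: 23 (2S,4S,6S)-2-[3,4-bis(benzyloxy)-5-methoxyphenyl]-6-{2-[3,4-bis(benzyloxy)phenyl]ethyl}oxan-4-ol
Conditions: TBAF (1.5 equiv), THF, 0 °C → rt
Reagents that add atoms: none
Why: Fluoride-driven desilylation breaks only the Si–O bond, so the axial (4S) carbinol is released with retention while the phenols stay masked against base and air.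

**Step 14**
Reactants: 23 (2S,4S,6S)-2-[3,4-bis(benzyloxy)-5-methoxyphenyl]-6-{2-[3,4-bis(benzyloxy)phenyl]ethyl}oxan-4-ol
Product: 24 (2S,4S,6S)-2-(3,4-dihydroxy-5-methoxyphenyl)-6-[2-(3,4-dihydroxyphenyl)ethyl]oxan-4-ol (CNP0196753.1)
Conditions: H2 (1 atm), 10 % Pd/C, EtOAc/MeOH 1:1, rt, stopped at full conversion; Celite filtration under Ar
Reagents that add atoms: none
Why: Under neutral 1 atm catalytic hydrogenolysis the four aryl benzyl ethers cleave much faster than the ring's secondary benzylic C2–O bond, no stereocentre is touched, and the air-sensitive bis-catechol appears only in this last neutral step.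

**Compound list**
1 | 3,4-bis(benzyloxy)benzaldehyde | O=Cc1ccc(OCc2ccccc2)c(OCc2ccccc2)c1 | starting material
2 | [3,4-bis(benzyloxy)phenyl]methanol | OCc1ccc(OCc2ccccc2)c(OCc2ccccc2)c1 | intermediate
3 | 1,2-bis(benzyloxy)-4-(chloromethyl)benzene | ClCc1ccc(OCc2ccccc2)c(OCc2ccccc2)c1 | intermediate
4 | ethyl acetoacetate | CCOC(=O)CC(C)=O | starting material
5 | sodium lithium dianion (bis-enolate) of ethyl acetoacetate | [Li+].[Na+].C=C([O-])C=C([O-])OCC | intermediate
6 | ethyl 5-[3,4-bis(benzyloxy)phenyl]-3-oxopentanoate | CCOC(=O)CC(=O)CCc1ccc(OCc2ccccc2)c(OCc2ccccc2)c1 | intermediate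
7 | ethyl (3S)-5-[3,4-bis(benzyloxy)phenyl]-3-hydroxypentanoate | CCOC(=O)C[C@@H](O)CCc1ccc(OCc2ccccc2)c(OCc2ccccc2)c1 | intermediate
8 | tert-butyl acetate | CC(=O)OC(C)(C)C | starting material
9 | lithium enolate of tert-butyl acetate | [Li+].C=C([O-])OC(C)(C)C | intermediate
10 | tert-butyl (5S)-7-[3,4-bis(benzyloxy)phenyl]-5-hydroxy-3-oxoheptanoate | CC(C)(C)OC(=O)CC(=O)C[C@@H](O)CCc1ccc(OCc2ccccc2)c(OCc2ccccc2)c1 | intermediate
11 | tert-butyl (3S,5S)-7-[3,4-bis(benzyloxy)phenyl]-3,5-dihydroxyheptanoate (syn-diol) | CC(C)(C)OC(=O)C[C@@H](O)C[C@@H](O)CCc1ccc(OCc2ccccc2)c(OCc2ccccc2)c1 | intermediate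
12 | (3S,5S)-7-[3,4-bis(benzyloxy)phenyl]-3,5-dihydroxyheptanoic acid | OC(=O)C[C@@H](O)C[C@@H](O)CCc1ccc(OCc2ccccc2)c(OCc2ccccc2)c1 | intermediate
13 | (4S,6S)-6-{2-[3,4-bis(benzyloxy)phenyl]ethyl}-4-hydroxyoxan-2-one (4-OH trans to the 6-chain) | O=C1C[C@@H](O)C[C@H](CCc2ccc(OCc3ccccc3)c(OCc3ccccc3)c2)O1 | intermediate
14 | (4S,6S)-6-{2-[3,4-bis(benzyloxy)phenyl]ethyl}-4-[(tert-butyldimethylsilyl)oxy]oxan-2-one | O=C1C[C@@H](O[Si](C)(C)C(C)(C)C)C[C@H](CCc2ccc(OCc3ccccc3)c(OCc3ccccc3)c2)O1 | intermediate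
15 | 5-bromo-2-hydroxy-3-methoxybenzaldehyde | COc1cc(Br)cc(C=O)c1O | starting material
16 | 5-bromo-2-hydroxy-3-methoxyphenyl formate | COc1cc(Br)cc(OC=O)c1O | intermediate
17 | 5-bromo-3-methoxybenzene-1,2-diol | COc1cc(Br)cc(O)c1O | intermediate
18 | 1,2-bis(benzyloxy)-5-bromo-3-methoxybenzene | COc1cc(Br)cc(OCc2ccccc2)c1OCc1ccccc1 | intermediate
19 | [3,4-bis(benzyloxy)-5-methoxyphenyl]lithium | [Li]c1cc(OC)c(OCc2ccccc2)c(OCc2ccccc2)c1 | intermediate
20 | (4S,6S)-2-[3,4-bis(benzyloxy)-5-methoxyphenyl]-6-{2-[3,4-bis(benzyloxy)phenyl]ethyl}-4-[(tert-butyldimethylsilyl)oxy]oxan-2-ol, C2 anomer mixture | COc1cc(C2(O)C[C@@H](O[Si](C)(C)C(C)(C)C)C[C@H](CCc3ccc(OCc4ccccc4)c(OCc4ccccc4)c3)O2)cc(OCc2ccccc2)c1OCc1ccccc1 | intermediate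
21 | (4S,6S)-2-aryl-4-silyloxy-6-(arylethyl)-3,4,5,6-tetrahydropyrylium (oxocarbenium ion from 20) | COc1cc(C=2C[C@@H](O[Si](C)(C)C(C)(C)C)C[C@H](CCc3ccc(OCc4ccccc4)c(OCc4ccccc4)c3)[O+]=2)cc(OCc2ccccc2)c1OCc1ccccc1 | intermediate
22 | tert-butyl({(2S,4S,6S)-2-[3,4-bis(benzyloxy)-5-methoxyphenyl]-6-{2-[3,4-bis(benzyloxy)phenyl]ethyl}oxan-4-yl}oxy)dimethylsilane (2,6-cis, 4-O axial) | COc1cc([C@@H]2C[C@@H](O[Si](C)(C)C(C)(C)C)C[C@H](CCc3ccc(OCc4ccccc4)c(OCc4ccccc4)c3)O2)cc(OCc2ccccc2)c1OCc1ccccc1 | intermediate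
23 | (2S,4S,6S)-2-[3,4-bis(benzyloxy)-5-methoxyphenyl]-6-{2-[3,4-bis(benzyloxy)phenyl]ethyl}oxan-4-ol | COc1cc([C@@H]2C[C@@H](O)C[C@H](CCc3ccc(OCc4ccccc4)c(OCc4ccccc4)c3)O2)cc(OCc2ccccc2)c1OCc1ccccc1 | intermediate
24 | (2S,4S,6S)-2-(3,4-dihydroxy-5-methoxyphenyl)-6-[2-(3,4-dihydroxyphenyl)ethyl]oxan-4-ol | COc1cc([C@@H]2C[C@@H](O)C[C@H](CCc3ccc(O)c(O)c3)O2)cc(O)c1O | target

**Totals and risks**

Total step count: 14. Longest linear sequence: 12 (steps 1–8 and 11–14). Steps 9–10 are the two-step side branch to 18.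

Risk 1, step 6. No panel enzyme may accept the bulky, poorly soluble 10, or none may give the (3S) alcohol cleanly. The fallback sets out from 10 and replaces catalyst control by substrate control (Narasaka–Prasad reduction).
- Et2BOMe in THF/MeOH at −78 °C ties the C5 hydroxyl and the C3 ketone into the diethylboron chelate F1.
- NaBH4 attacks the chair-like chelate axially to give the sodium syn-diol diethylborate F2.
- Co-evaporation with AcOH/MeOH strips the boron, and the route is rejoined at 11.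
- The biocatalytic reduction would then be moved to the smaller ketone 6 (6 → 7) with an (S)-selective ketoreductase.

Risk 2, step 11. Aryllithium 19 may enolise lactone 14, which leads to β-elimination of the silyloxy group, or it may add twice. The fallback sets out from 14 and makes the C–aryl bond on an open chain.
- MeNH(OMe)·HCl/AlMe3 in CH2Cl2 opens the lactone to the δ-hydroxy Weinreb amide F3.
- TESCl/imidazole caps it as the triethylsilyl ether F4.
- Aryllithium 19, made from 18 as before, adds once through the stable chelated tetrahedral adduct to give the open-chain aryl ketone F5.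
- AcOH/THF/H2O removes only the TES group, the freed δ-hydroxy ketone closes, and the route is rejoined at 20.

Risk 3, step 12. The β-silyloxy ketone tautomer may eliminate, or the axial silyloxy group may erode facial selectivity. The fallback sets out from 20 and closes the ring under thermodynamic rather than kinetic control.
- NaBH4 in MeOH reduces the open tautomer to the 1,5-diol F6, a mixture of C1 epimers.
- Catalytic CSA in CH2Cl2 (0 °C → rt) ionises the p-alkoxybenzylic alcohol reversibly.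
- The C5 hydroxyl traps the cation (SN1 cyclodehydration) and equilibration funnels both epimers to the 2,6-diequatorial oxane, so the route is rejoined at 22.

**Further compounds**
F1 | step 6 | tert-butyl (5S)-7-[3,4-bis(benzyloxy)phenyl]-5-[(diethylboranyl)oxy]-3-oxoheptanoate (boron chelated by the C3 ketone) | CC(C)(C)OC(=O)CC(=O)C[C@H](CCc1ccc(OCc2ccccc2)c(OCc2ccccc2)c1)OB(CC)CC
F2 | step 6 | sodium cyclic diethylborate of the syn-(3S,5S)-diol 11 (2,2-diethyl-1,3,2-dioxaborinan-2-uide) | [Na+].CC[B-]1(CC)O[C@H](CC(=O)OC(C)(C)C)C[C@H](CCc2ccc(OCc3ccccc3)c(OCc3ccccc3)c2)O1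
F3 | step 11 | (3S,5S)-7-[3,4-bis(benzyloxy)phenyl]-3-[(tert-butyldimethylsilyl)oxy]-5-hydroxy-N-methoxy-N-methylheptanamide | CON(C)C(=O)C[C@@H](O[Si](C)(C)C(C)(C)C)C[C@@H](O)CCc1ccc(OCc2ccccc2)c(OCc2ccccc2)c1
F4 | step 11 | (3S,5S)-7-[3,4-bis(benzyloxy)phenyl]-3-[(tert-butyldimethylsilyl)oxy]-N-methoxy-N-methyl-5-[(triethylsilyl)oxy]heptanamide | CON(C)C(=O)C[C@@H](O[Si](C)(C)C(C)(C)C)C[C@@H](O[Si](CC)(CC)CC)CCc1ccc(OCc2ccccc2)c(OCc2ccccc2)c1
F5 | step 11 | (3S,5S)-1-[3,4-bis(benzyloxy)-5-methoxyphenyl]-7-[3,4-bis(benzyloxy)phenyl]-3-[(tert-butyldimethylsilyl)oxy]-5-[(triethylsilyl)oxy]heptan-1-one | COc1cc(C(=O)C[C@@H](O[Si](C)(C)C(C)(C)C)C[C@@H](O[Si](CC)(CC)CC)CCc2ccc(OCc3ccccc3)c(OCc3ccccc3)c2)cc(OCc2ccccc2)c1OCc1ccccc1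
F6 | step 12 | (3S,5S)-1-[3,4-bis(benzyloxy)-5-methoxyphenyl]-7-[3,4-bis(benzyloxy)phenyl]-3-[(tert-butyldimethylsilyl)oxy]heptane-1,5-diol (C1 epimers) | COc1cc(C(O)C[C@@H](O[Si](C)(C)C(C)(C)C)C[C@@H](O)CCc2ccc(OCc3ccccc3)c(OCc3ccccc3)c2)cc(OCc2ccccc2)c1OCc1ccccc1
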